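**Retrosynthetic overview**
1. Target 34 ⇒ desilylation of 33; 33 ⇒ Wittig formation of C11=C12 from the C25 ε-end ylide 31 and the C15 β-end keto-enal ester 14 (carotenoid numbering).
2. 14 ⇒ oxidative opening of the 2,3-disubstituted furan 12; furan C2 is a masked C8 carbonyl, so the 2-furyl anion of furan-3-ylmethanol is an acyl-anion equivalent that brings C8, C9, C10, C11 and C19–O in one piece.
3. Key bond C7–C8: alkylation of that furyl anion with allylic bromide 7 (acyl carbon plus allylic halide carbon, both acceptor carbons); 7 ⇐ (4R,6R)-actinol, which supplies the 3R centre.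
4. 31 ⇐ C15 phosphonium salt 23 + C10 dialdehyde 24; 23 ⇐ racemic α-ionone (HWE, allylic oxidation, catalyst-controlled transfer hydrogenation sets 3′R; 6′R is obtained by separating diastereomers).
5. No carbocycle is built: the β ring comes from actinol, the ε ring from α-ionone; the furan ring is bought, used as the reversed-polarity carrier and opened in step 7.

Assumption: the target is the all-E (3R,3′R,6′R) isomer encoded in the SMILES (siphonaxanthin 19-(2E)-dodec-2-enoate); commercial α-ionone is the racemate, and 1, 5, 8, 11, 16 and 24 are bought.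

**Route**

Step 1
Reactants: 1 (4R,6R)-4-hydroxy-2,2,6-trimethylcyclohexan-1-one (actinol)
Product: 2 (4R,6R)-2,2,6-trimethyl-4-(triethylsilyloxy)cyclohexan-1-one
Conditions: TESCl, imidazole, DMF, 0 °C → rt
Reagents that add atoms: triethylsilyl chloride, CC[Si](Cl)(CC)CC
Why: Imidazole-promoted silyl ether formation masks the only hydroxyl for the organometallic and acylation steps and touches neither stereocentre.

Step 2
Reactants: 2 (4R,6R)-2,2,6-trimethyl-4-(triethylsilyloxy)cyclohexan-1-one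
Product: 4 (4R)-2,6,6-trimethyl-4-(triethylsilyloxy)cyclohex-1-en-1-yl trifluoromethanesulfonate, via potassium enolate 3 (not isolated)
Conditions: KN(SiMe3)2, THF, −78 °C; then PhNTf2, −78 → 0 °C
Reagents that add atoms: N-phenylbis(trifluoromethanesulfonimide), O=S(=O)(N(c1ccccc1)S(=O)(=O)C(F)(F)F)C(F)(F)F
Why: Enolisation is possible only toward C6 (C2 is quaternary) and O-triflation of the enolate gives the tetrasubstituted enol triflate; the C6 centre is erased on purpose and the silyloxy carbon, γ to the enolate carbon, cannot eliminate.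

Step 3
Reactants: 4 (4R)-2,6,6-trimethyl-4-(triethylsilyloxy)cyclohex-1-en-1-yl trifluoromethanesulfonate; 5 (tributylstannyl)methanol
Product: 6 [(4R)-2,6,6-trimethyl-4-(triethylsilyloxy)cyclohex-1-en-1-yl]methanol
Conditions: Pd(PPh3)4 (5 mol %), LiCl, 1,4-dioxane, 100 °C
Reagents that add atoms: none
Why: Migita–Kosugi–Stille coupling transfers the hydroxymethyl group of 5 in preference to butyl to the vinylpalladium species and installs C7 as a primary allylic alcohol without affecting the stereocentre.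

Step 4
Reactants: 6 [(4R)-2,6,6-trimethyl-4-(triethylsilyloxy)cyclohex-1-en-1-yl]methanol
Product: 7 {[(1R)-4-(bromomethyl)-3,5,5-trimethylcyclohex-3-en-1-yl]oxy}triethylsilane
Conditions: CBr4, PPh3, 2,6-lutidine (0.2 equiv), CH2Cl2, −20 → 0 °C
Reagents that add atoms: carbon tetrabromide, BrC(Br)(Br)Br
Why: Appel bromination converts the primary allylic alcohol into the bromide under near-neutral conditions that the TES ether tolerates, and allylic transposition to the fully substituted C5 terminus does not compete.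

Step 5
Reactants: 7 {[(1R)-4-(bromomethyl)-3,5,5-trimethylcyclohex-3-en-1-yl]oxy}triethylsilane; 8 furan-3-ylmethanol
Product: 10 (2-{[(4R)-2,6,6-trimethyl-4-(triethylsilyloxy)cyclohex-1-en-1-yl]methyl}furan-3-yl)methanol, via dilithiated furanmethanol 9 (not isolated)
Conditions: 8, n-BuLi (2.2 equiv), THF, −78 → 0 °C; then copper monoiodide CuI (10 mol %), 7, DMPU, −78 °C → rt; H2O quench
Reagents that add atoms: none
Why: Alkoxide-directed ortho-lithiation of 8 at C2 gives a 2-furyl anion that is a masked acyl anion (furan C2 becomes the C8 ketone on ring opening), and its copper-catalysed SN2 alkylation by the allylic bromide joins C7 and C8, two carbons that are both acceptors in normal polarity; no stereocentre is formed.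

Step 6
Reactants: 10 (2-{[(4R)-2,6,6-trimethyl-4-(triethylsilyloxy)cyclohex-1-en-1-yl]methyl}furan-3-yl)methanol; 11 (2E)-dodec-2-enoic acid
Product: 12 (2-{[(4R)-2,6,6-trimethyl-4-(triethylsilyloxy)cyclohex-1-en-1-yl]methyl}furan-3-yl)methyl (2E)-dodec-2-enoate
Conditions: DCC, DMAP (5 mol %), CH2Cl2, 0 °C → rt
Reagents that add atoms: none
Why: Steglich esterification acylates the only free hydroxyl (the future C19–OH) while the furan is still intact, and catalytic DMAP at low temperature keeps the enoate conjugated and E.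

Step 7
Reactants: 12 (2-{[(4R)-2,6,6-trimethyl-4-(triethylsilyloxy)cyclohex-1-en-1-yl]methyl}furan-3-yl)methyl (2E)-dodec-2-enoate
Product: 14 (2E)-4-oxo-2-{[(4R)-2,6,6-trimethyl-4-(triethylsilyloxy)cyclohex-1-en-1-yl]acetyl}but-2-en-1-yl (2E)-dodec-2-enoate, via Z keto-enal 13 (not isolated)
Conditions: NBS (1.0 equiv), NaHCO3, acetone/H2O 10:1, −20 °C; then I2 (2 mol %), CH2Cl2, rt, daylight
Reagents that add atoms: water, O
Why: Achmatowicz-type oxidative furan opening (bromonium attack at the free C5 of the electron-rich furan, then hydrolysis) releases the Z 2-ene-1,4-dicarbonyl with ketone C8 and aldehyde C11, and iodine-catalysed equilibration gives the more stable isomer with the two carbonyls trans, which is the 9E geometry of the target.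

Step 8
Reactants: 15 (±)-α-ionone, (3E)-4-(2,6,6-trimethylcyclohex-2-en-1-yl)but-3-en-2-one; 16 triethyl phosphonoacetate
Product: 18 ethyl (2E,4E)-3-methyl-5-(2,6,6-trimethylcyclohex-2-en-1-yl)penta-2,4-dienoate (racemic), via sodium phosphonate carbanion 17 (not isolated)
Conditions: 16, NaH, THF, 0 °C; then 15, 0 °C → reflux; chromatography (2E isomer)
Reagents that add atoms: none
Why: Horner–Wadsworth–Emmons olefination of the methyl ketone adds C10′ and C11′ and gives mainly the 2E dienoate, from which the minor 2Z isomer is removed.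

Step 9
Reactants: 18 ethyl (2E,4E)-3-methyl-5-(2,6,6-trimethylcyclohex-2-en-1-yl)penta-2,4-dienoate (racemic)
Product: 19 ethyl (2E,4E)-3-methyl-5-(2,6,6-trimethyl-4-oxocyclohex-2-en-1-yl)penta-2,4-dienoate (racemic)
Conditions: t-BuOOH (70% aq.), aq. NaOCl, K2CO3, MeCN, 0 °C
Reagents that add atoms: tert-butyl hydroperoxide, CC(C)(C)OO
Why: Radical allylic oxidation by tert-butylperoxyl radicals attacks the ring allylic CH2 and gives the cyclohexenone, as known for α-ionone and its C15 homologues.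

Step 10
Reactants: 19 ethyl (2E,4E)-3-methyl-5-(2,6,6-trimethyl-4-oxocyclohex-2-en-1-yl)penta-2,4-dienoate (racemic)
Product: 20 ethyl (2E,4E)-5-[(1R,4R)-4-hydroxy-2,6,6-trimethylcyclohex-2-en-1-yl]-3-methylpenta-2,4-dienoate
Conditions: RuCl[(R,R)-TsDPEN](p-cymene) (1 mol %), HCO2Na, H2O/CH2Cl2, 30 °C; chromatography
Reagents that add atoms: none
Why: Noyori asymmetric transfer hydrogenation reduces the ring enone carbonyl under catalyst control (same local environment as the C4 carbonyl of ketoisophorone; alkenyl side as the π group) and sets 4R in both enantiomers of 19, so the (1R) enantiomer gives trans 20 and the (1S) enantiomer gives the cis diastereomer, which is separated.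

Step 11
Reactants: 20 ethyl (2E,4E)-5-[(1R,4R)-4-hydroxy-2,6,6-trimethylcyclohex-2-en-1-yl]-3-methylpenta-2,4-dienoate
Product: 21 (2E,4E)-5-[(1R,4R)-4-hydroxy-2,6,6-trimethylcyclohex-2-en-1-yl]-3-methylpenta-2,4-dien-1-ol
Conditions: i-Bu2AlH (3.3 equiv), CH2Cl2, −78 → 0 °C; aq. potassium sodium tartrate
Reagents that add atoms: none
Why: Aluminium hydride 1,2-reduction of the conjugated ester gives the primary dienylic alcohol and leaves the diene and both stereocentres untouched.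

Step 12
Reactants: 21 (2E,4E)-5-[(1R,4R)-4-hydroxy-2,6,6-trimethylcyclohex-2-en-1-yl]-3-methylpenta-2,4-dien-1-ol
Product: 23 {(2E,4E)-5-[(1R,4R)-4-hydroxy-2,6,6-trimethylcyclohex-2-en-1-yl]-3-methylpenta-2,4-dien-1-yl}triphenylphosphonium bromide, via C15 allylic bromide 22 (not isolated)
Conditions: CBr4 (1.05 equiv), PPh3 (1.1 equiv), 2,6-lutidine, CH2Cl2, −30 °C; then PPh3 (1.2 equiv), rt
Reagents that add atoms: triphenylphosphine, c1ccc(cc1)P(c1ccccc1)c1ccccc1; carbon tetrabromide, BrC(Br)(Br)Br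
Why: Appel bromination is selective for the primary dienylic alcohol over the ring secondary alcohol, and SN2 quaternisation of PPh3 follows in the same flask; acid is avoided because it would ionise and epimerise the ring allylic 4-OH.

Step 13
Reactants: 23 {(2E,4E)-5-[(1R,4R)-4-hydroxy-2,6,6-trimethylcyclohex-2-en-1-yl]-3-methylpenta-2,4-dien-1-yl}triphenylphosphonium bromide; 24 (2E,4E,6E)-2,7-dimethylocta-2,4,6-trienedial
Product: 27 (2E,4E,6E,8E,10E,12E)-13-[(1R,4R)-4-hydroxy-2,6,6-trimethylcyclohex-2-en-1-yl]-2,7,11-trimethyltrideca-2,4,6,8,10,12-hexaenal, via C15 ylide 25 (not isolated), via 8Z aldehyde 26 (not isolated)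
Conditions: NaOMe (1.05 equiv), MeOH/CH2Cl2, 0 °C; 24 (1.5 equiv), 0 °C → rt; then n-heptane, 90 °C
Reagents that add atoms: none
Why: Wittig mono-olefination of the excess C10 dialdehyde stops after one condensation because the product aldehyde is less electrophilic, and the part formed as the 8Z isomer is equilibrated thermally to all-E.

Step 14
Reactants: 27 (2E,4E,6E,8E,10E,12E)-13-[(1R,4R)-4-hydroxy-2,6,6-trimethylcyclohex-2-en-1-yl]-2,7,11-trimethyltrideca-2,4,6,8,10,12-hexaenal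
Product: 28 (2E,4E,6E,8E,10E,12E)-13-[(1R,4R)-4-hydroxy-2,6,6-trimethylcyclohex-2-en-1-yl]-2,7,11-trimethyltrideca-2,4,6,8,10,12-hexaen-1-ol
Conditions: NaBH4, MeOH/THF, 0 °C
Reagents that add atoms: none
Why: Borohydride 1,2-reduction of the polyenal gives the primary polyenylic alcohol cleanly.

Step 15
Reactants: 28 (2E,4E,6E,8E,10E,12E)-13-[(1R,4R)-4-hydroxy-2,6,6-trimethylcyclohex-2-en-1-yl]-2,7,11-trimethyltrideca-2,4,6,8,10,12-hexaen-1-ol
Product: 30 {(2E,4E,6E,8E,10E,12E)-13-[(1R,4R)-4-hydroxy-2,6,6-trimethylcyclohex-2-en-1-yl]-2,7,11-trimethyltrideca-2,4,6,8,10,12-hexaen-1-yl}triphenylphosphonium bromide, via C25 allylic bromide 29 (not isolated)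
Conditions: CBr4 (1.05 equiv), PPh3 (1.1 equiv), 2,6-lutidine, CH2Cl2, −30 °C, dark; then PPh3 (1.2 equiv), 0 °C
Reagents that add atoms: triphenylphosphine, c1ccc(cc1)P(c1ccccc1)c1ccccc1; carbon tetrabromide, BrC(Br)(Br)Br
Why: Appel bromination of the primary polyenylic alcohol and in-flask SN2 trapping of the labile bromide by PPh3 give the C25 Wittig salt without acid, so the ring allylic alcohol keeps its configuration.

Step 16
Reactants: 30 {(2E,4E,6E,8E,10E,12E)-13-[(1R,4R)-4-hydroxy-2,6,6-trimethylcyclohex-2-en-1-yl]-2,7,11-trimethyltrideca-2,4,6,8,10,12-hexaen-1-yl}triphenylphosphonium bromide; 14 (2E)-4-oxo-2-{[(4R)-2,6,6-trimethyl-4-(triethylsilyloxy)cyclohex-1-en-1-yl]acetyl}but-2-en-1-yl (2E)-dodec-2-enoate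
Product: 33 (3R,3′R,6′R)-3′-hydroxy-8-oxo-3-(triethylsilyloxy)-7,8-dihydro-β,ε-caroten-19-yl (2E)-dodec-2-enoate, via C25 ylide 31 (not isolated), via 11Z isomer 32 (not isolated)
Conditions: NaN(SiMe3)2 (1.0 equiv), THF, −78 → 0 °C; then 14, −78 → −20 °C; then EtOAc, 60 °C, dark
Reagents that add atoms: none
Why: Wittig olefination with the preformed, base-free ylide takes place at the aldehyde (far more electrophilic than the hindered enone ketone) and forms C11=C12, the 11Z portion is equilibrated thermally to all-E, and no stereocentre is touched.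

Step 17
Reactants: 33 (3R,3′R,6′R)-3′-hydroxy-8-oxo-3-(triethylsilyloxy)-7,8-dihydro-β,ε-caroten-19-yl (2E)-dodec-2-enoate
Product: 34 (3R,3′R,6′R)-3,3′-dihydroxy-8-oxo-7,8-dihydro-β,ε-caroten-19-yl (2E)-dodec-2-enoate (target)
Conditions: HF·pyridine, pyridine, THF, 0 °C
Reagents that add atoms: none
Why: Buffered fluoride desilylation removes the secondary TES ether within minutes and is mild enough for the polyene, the allylic ester and the ε-ring allylic alcohol.

**Compound list**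
1 | (4R,6R)-4-hydroxy-2,2,6-trimethylcyclohexan-1-one (actinol) | O=C1[C@H](C)C[C@@H](O)CC1(C)C | starting material
2 | (4R,6R)-2,2,6-trimethyl-4-(triethylsilyloxy)cyclohexan-1-one | O=C1[C@H](C)C[C@@H](O[Si](CC)(CC)CC)CC1(C)C | intermediate
3 | potassium (4R)-2,6,6-trimethyl-4-(triethylsilyloxy)cyclohex-1-en-1-olate | [K+].[O-]C1=C(C)C[C@@H](O[Si](CC)(CC)CC)CC1(C)C | intermediate
4 | (4R)-2,6,6-trimethyl-4-(triethylsilyloxy)cyclohex-1-en-1-yl trifluoromethanesulfonate | FC(F)(F)S(=O)(=O)OC1=C(C)C[C@@H](O[Si](CC)(CC)CC)CC1(C)C | intermediate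
5 | (tributylstannyl)methanol | CCCC[Sn](CCCC)(CCCC)CO | starting material
6 | [(4R)-2,6,6-trimethyl-4-(triethylsilyloxy)cyclohex-1-en-1-yl]methanol | OCC1=C(C)C[C@@H](O[Si](CC)(CC)CC)CC1(C)C | intermediate
7 | {[(1R)-4-(bromomethyl)-3,5,5-trimethylcyclohex-3-en-1-yl]oxy}triethylsilane | BrCC1=C(C)C[C@@H](O[Si](CC)(CC)CC)CC1(C)C | intermediate
8 | furan-3-ylmethanol | OCc1ccoc1 | starting material
9 | lithium (2-lithiofuran-3-yl)methanolate | [Li]OCc1ccoc1[Li] | intermediate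
10 | (2-{[(4R)-2,6,6-trimethyl-4-(triethylsilyloxy)cyclohex-1-en-1-yl]methyl}furan-3-yl)methanol | OCc1ccoc1CC1=C(C)C[C@@H](O[Si](CC)(CC)CC)CC1(C)C | intermediate
11 | (2E)-dodec-2-enoic acid | CCCCCCCCC/C=C/C(=O)O | starting material
12 | (2-{[(4R)-2,6,6-trimethyl-4-(triethylsilyloxy)cyclohex-1-en-1-yl]methyl}furan-3-yl)methyl (2E)-dodec-2-enoate | CCCCCCCCC/C=C/C(=O)OCc1ccoc1CC1=C(C)C[C@@H](O[Si](CC)(CC)CC)CC1(C)C | intermediate
13 | (2Z)-4-oxo-2-{[(4R)-2,6,6-trimethyl-4-(triethylsilyloxy)cyclohex-1-en-1-yl]acetyl}but-2-en-1-yl (2E)-dodec-2-enoate | CCCCCCCCC/C=C/C(=O)OC/C(=C/C=O)C(=O)CC1=C(C)C[C@@H](O[Si](CC)(CC)CC)CC1(C)C | intermediate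
14 | (2E)-4-oxo-2-{[(4R)-2,6,6-trimethyl-4-(triethylsilyloxy)cyclohex-1-en-1-yl]acetyl}but-2-en-1-yl (2E)-dodec-2-enoate | CCCCCCCCC/C=C/C(=O)OC\C(=C/C=O)C(=O)CC1=C(C)C[C@@H](O[Si](CC)(CC)CC)CC1(C)C | intermediate
15 | (±)-α-ionone, (3E)-4-(2,6,6-trimethylcyclohex-2-en-1-yl)but-3-en-2-one | CC(=O)/C=C/C1C(C)=CCCC1(C)C | starting material
16 | triethyl phosphonoacetate | CCOC(=O)CP(=O)(OCC)OCC | starting material
17 | sodium salt of triethyl phosphonoacetate (carbanion) | [Na+].CCOC(=O)[CH-]P(=O)(OCC)OCC | intermediate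
18 | ethyl (2E,4E)-3-methyl-5-(2,6,6-trimethylcyclohex-2-en-1-yl)penta-2,4-dienoate (racemic) | CCOC(=O)/C=C(C)/C=C/C1C(C)=CCCC1(C)C | intermediate
19 | ethyl (2E,4E)-3-methyl-5-(2,6,6-trimethyl-4-oxocyclohex-2-en-1-yl)penta-2,4-dienoate (racemic) | CCOC(=O)/C=C(C)/C=C/C1C(C)=CC(=O)CC1(C)C | intermediate
20 | ethyl (2E,4E)-5-[(1R,4R)-4-hydroxy-2,6,6-trimethylcyclohex-2-en-1-yl]-3-methylpenta-2,4-dienoate | CCOC(=O)/C=C(C)/C=C/[C@H]1C(C)=C[C@H](O)CC1(C)C | intermediate
21 | (2E,4E)-5-[(1R,4R)-4-hydroxy-2,6,6-trimethylcyclohex-2-en-1-yl]-3-methylpenta-2,4-dien-1-ol | OC/C=C(C)/C=C/[C@H]1C(C)=C[C@H](O)CC1(C)C | intermediate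
22 | (1R,4R)-4-[(1E,3E)-5-bromo-3-methylpenta-1,3-dien-1-yl]-3,5,5-trimethylcyclohex-2-en-1-ol | BrC/C=C(C)/C=C/[C@H]1C(C)=C[C@H](O)CC1(C)C | intermediate
23 | {(2E,4E)-5-[(1R,4R)-4-hydroxy-2,6,6-trimethylcyclohex-2-en-1-yl]-3-methylpenta-2,4-dien-1-yl}triphenylphosphonium bromide | [Br-].c1ccccc1[P+](c1ccccc1)(c1ccccc1)C/C=C(C)/C=C/[C@H]1C(C)=C[C@H](O)CC1(C)C | intermediate
24 | (2E,4E,6E)-2,7-dimethylocta-2,4,6-trienedial | O=C/C(C)=C/C=C/C=C(C)/C=O | starting material
25 | ylide of 23, (1R,4R)-3,5,5-trimethyl-4-[(1E,3E)-3-methyl-5-(triphenyl-λ5-phosphanylidene)penta-1,3-dien-1-yl]cyclohex-2-en-1-ol | c1ccccc1P(c1ccccc1)(c1ccccc1)=C/C=C(C)/C=C/[C@H]1C(C)=C[C@H](O)CC1(C)C | intermediate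
26 | (2E,4E,6E,8Z,10E,12E)-13-[(1R,4R)-4-hydroxy-2,6,6-trimethylcyclohex-2-en-1-yl]-2,7,11-trimethyltrideca-2,4,6,8,10,12-hexaenal | O=C/C(C)=C/C=C/C=C(C)/C=C\C=C(C)\C=C\[C@H]1C(C)=C[C@H](O)CC1(C)C | intermediate
27 | (2E,4E,6E,8E,10E,12E)-13-[(1R,4R)-4-hydroxy-2,6,6-trimethylcyclohex-2-en-1-yl]-2,7,11-trimethyltrideca-2,4,6,8,10,12-hexaenal | O=C/C(C)=C/C=C/C=C(C)/C=C/C=C(C)/C=C/[C@H]1C(C)=C[C@H](O)CC1(C)C | intermediate
28 | (2E,4E,6E,8E,10E,12E)-13-[(1R,4R)-4-hydroxy-2,6,6-trimethylcyclohex-2-en-1-yl]-2,7,11-trimethyltrideca-2,4,6,8,10,12-hexaen-1-ol | OC/C(C)=C/C=C/C=C(C)/C=C/C=C(C)/C=C/[C@H]1C(C)=C[C@H](O)CC1(C)C | intermediate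
29 | (1R,4R)-4-[(1E,3E,5E,7E,9E,11E)-13-bromo-3,7,12-trimethyltrideca-1,3,5,7,9,11-hexaen-1-yl]-3,5,5-trimethylcyclohex-2-en-1-ol | BrC/C(C)=C/C=C/C=C(C)/C=C/C=C(C)/C=C/[C@H]1C(C)=C[C@H](O)CC1(C)C | intermediate
30 | {(2E,4E,6E,8E,10E,12E)-13-[(1R,4R)-4-hydroxy-2,6,6-trimethylcyclohex-2-en-1-yl]-2,7,11-trimethyltrideca-2,4,6,8,10,12-hexaen-1-yl}triphenylphosphonium bromide | [Br-].c1ccccc1[P+](c1ccccc1)(c1ccccc1)C/C(C)=C/C=C/C=C(C)/C=C/C=C(C)/C=C/[C@H]1C(C)=C[C@H](O)CC1(C)C | intermediate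
31 | ylide of 30 (C25 triphenylphosphoranylidene hexaene) | c1ccccc1P(c1ccccc1)(c1ccccc1)=C/C(C)=C/C=C/C=C(C)/C=C/C=C(C)/C=C/[C@H]1C(C)=C[C@H](O)CC1(C)C | intermediate
32 | (11Z)-isomer of 33 | CCCCCCCCC/C=C/C(=O)OC\C(=C/C=C\C(C)=C\C=C\C=C(C)\C=C\C=C(C)\C=C\[C@H]1C(C)=C[C@H](O)CC1(C)C)C(=O)CC1=C(C)C[C@@H](O[Si](CC)(CC)CC)CC1(C)C | intermediate
33 | (3R,3′R,6′R)-3′-hydroxy-8-oxo-3-(triethylsilyloxy)-7,8-dihydro-β,ε-caroten-19-yl (2E)-dodec-2-enoate | CCCCCCCCC/C=C/C(=O)OC\C(=C/C=C/C(C)=C/C=C/C=C(C)/C=C/C=C(C)/C=C/[C@H]1C(C)=C[C@H](O)CC1(C)C)C(=O)CC1=C(C)C[C@@H](O[Si](CC)(CC)CC)CC1(C)C | intermediate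
34 | (3R,3′R,6′R)-3,3′-dihydroxy-8-oxo-7,8-dihydro-β,ε-caroten-19-yl (2E)-dodec-2-enoate | CCCCCCCCC/C=C/C(=O)OC\C(=C/C=C/C(C)=C/C=C/C=C(C)/C=C/C=C(C)/C=C/[C@H]1C(C)=C[C@H](O)CC1(C)C)C(=O)CC1=C(C)C[C@@H](O)CC1(C)C | target

**Step count and risks**
Total: 17 steps. Longest linear sequence: 10 steps (15 → 34, steps 8 to 17); the β-end branch from 1 is 9 steps (steps 1 to 7, 16, 17).

Three steps most likely to fail:

Step 3. The enol triflate is tetrasubstituted and flanked by a quaternary carbon, so transfer of the CH2OH group from tin may be too slow and butyl transfer or triflate reduction may take over. Fallback: setting out from 4, carbonylation with Pd(OAc)2/PPh3 (CO 1 atm, MeOH, Et3N, DMF, 60 °C) gives methyl (4R)-2,6,6-trimethyl-4-(triethylsilyloxy)cyclohex-1-ene-1-carboxylate F1, and i-Bu2AlH reduction of this ester (CH2Cl2, −78 °C) comes back to the route at 6.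

Step 7. NBS must react with the furan faster than with the tetrasubstituted ring alkene, and the Z to E equilibration must not cost the allylic acyloxy group. Fallback: setting out from 12, dye-sensitised photo-oxygenation (O2, methylene blue, hν, MeOH, −78 °C) engages only the furan diene in a [4+2] cycloaddition and methanol opens the endoperoxide to [5-hydroperoxy-2-methoxy-2-{[(4R)-2,6,6-trimethyl-4-(triethylsilyloxy)cyclohex-1-en-1-yl]methyl}-2,5-dihydrofuran-3-yl]methyl (2E)-dodec-2-enoate F2; Me2S reduction in the same flask collapses it to the Z keto-enal, coming back to the route at 13, which is isomerised to 14 as before.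

Step 16. The aldehyde partner is an ene-dicarbonyl with an allylic acyloxy leaving group and acidic C7 hydrogens, so conjugate addition with SN2′ loss of dodecenoate, or enolisation, may compete with carbonyl addition of the ylide. Fallback: carry C19–O as a silyl ether and acylate last. Setting out from 10, TESCl/imidazole gives triethyl[(2-{[(4R)-2,6,6-trimethyl-4-(triethylsilyloxy)cyclohex-1-en-1-yl]methyl}furan-3-yl)methoxy]silane F3. NBS/NaHCO3 opening gives (2Z)-4-oxo-3-[(triethylsilyloxy)methyl]-5-[(4R)-2,6,6-trimethyl-4-(triethylsilyloxy)cyclohex-1-en-1-yl]pent-2-enal F4, and iodine equilibration gives the (2E)-isomer F5. Wittig reaction of F5 with ylide 31 gives (11Z)-3,19-bis-O-triethylsilylsiphonaxanthin F6 and, after heating, all-E 3,19-bis-O-triethylsilylsiphonaxanthin F7. HF·pyridine then gives siphonaxanthin, (3R,3′R,6′R)-3,19,3′-trihydroxy-7,8-dihydro-β,ε-caroten-8-one F8. Its primary allylic 19-OH is acylated in preference to the two secondary ring hydroxyls with 11 (DCC 1.0 equiv, DMAP 5 mol %, CH2Cl2, −20 °C), coming back to the route at 34.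

**Further compounds**
F1 | step 3 | methyl (4R)-2,6,6-trimethyl-4-(triethylsilyloxy)cyclohex-1-ene-1-carboxylate | COC(=O)C1=C(C)C[C@@H](O[Si](CC)(CC)CC)CC1(C)C
F2 | step 7 | [5-hydroperoxy-2-methoxy-2-{[(4R)-2,6,6-trimethyl-4-(triethylsilyloxy)cyclohex-1-en-1-yl]methyl}-2,5-dihydrofuran-3-yl]methyl (2E)-dodec-2-enoate (diastereomer mixture at the two acetal carbons) | CCCCCCCCC/C=C/C(=O)OCC1=CC(OO)OC1(OC)CC1=C(C)C[C@@H](O[Si](CC)(CC)CC)CC1(C)C
F3 | step 16 | triethyl[(2-{[(4R)-2,6,6-trimethyl-4-(triethylsilyloxy)cyclohex-1-en-1-yl]methyl}furan-3-yl)methoxy]silane | CC[Si](CC)(CC)OCc1ccoc1CC1=C(C)C[C@@H](O[Si](CC)(CC)CC)CC1(C)C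
F4 | step 16 | (2Z)-4-oxo-3-[(triethylsilyloxy)methyl]-5-[(4R)-2,6,6-trimethyl-4-(triethylsilyloxy)cyclohex-1-en-1-yl]pent-2-enal | CC[Si](CC)(CC)OC/C(=C/C=O)C(=O)CC1=C(C)C[C@@H](O[Si](CC)(CC)CC)CC1(C)C
F5 | step 16 | (2E)-4-oxo-3-[(triethylsilyloxy)methyl]-5-[(4R)-2,6,6-trimethyl-4-(triethylsilyloxy)cyclohex-1-en-1-yl]pent-2-enal | CC[Si](CC)(CC)OC\C(=C/C=O)C(=O)CC1=C(C)C[C@@H](O[Si](CC)(CC)CC)CC1(C)C
F6 | step 16 | (11Z)-3,19-bis-O-triethylsilylsiphonaxanthin | CC[Si](CC)(CC)OC\C(=C/C=C\C(C)=C\C=C\C=C(C)\C=C\C=C(C)\C=C\[C@H]1C(C)=C[C@H](O)CC1(C)C)C(=O)CC1=C(C)C[C@@H](O[Si](CC)(CC)CC)CC1(C)C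
F7 | step 16 | all-E 3,19-bis-O-triethylsilylsiphonaxanthin | CC[Si](CC)(CC)OC\C(=C/C=C/C(C)=C/C=C/C=C(C)/C=C/C=C(C)/C=C/[C@H]1C(C)=C[C@H](O)CC1(C)C)C(=O)CC1=C(C)C[C@@H](O[Si](CC)(CC)CC)CC1(C)C
F8 | step 16 | siphonaxanthin, (3R,3′R,6′R)-3,19,3′-trihydroxy-7,8-dihydro-β,ε-caroten-8-one | OC\C(=C/C=C/C(C)=C/C=C/C=C(C)/C=C/C=C(C)/C=C/[C@H]1C(C)=C[C@H](O)CC1(C)C)C(=O)CC1=C(C)C[C@@H](O)CC1(C)C
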